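**Retrosynthetic overview**
- The target is traced back, by ammonolysis of a 3-O-benzoate and by 7-O-prenylation, to 3-O-benzoyl kaempferide; the prenyl ether goes on late because it would not survive the hot key step.
- Key disconnection: ring C is cut at C4–C4a and O1–C2 in one retro-step (Mentzer-type thermal annulation), giving unprotected phloroglucinol and ethyl 2-(benzoyloxy)-3-(4-methoxyphenyl)-3-oxopropanoate. The C3 oxygen is carried in at the final oxidation level, so there is no chalcone, no Algar–Flynn–Oyamada oxidation (which diverts to aurones for 6'-oxygenated chalcones) and no protecting group on ring A.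
- The α-benzoyloxy β-ketoester comes from commercial ethyl 3-(4-methoxyphenyl)-3-oxopropanoate and dibenzoyl peroxide.
- Ring order: rings A and B are bought intact; ring C is the only ring made (step 2).

Assumption: the target has no stereocentre and no stereogenic double bond, so no enantiocontrol is needed; compound 2 has one labile stereocentre, is used as the racemate, and that centre becomes sp2 in step 2.

**Step 1**
Reactants: 1 ethyl 3-(4-methoxyphenyl)-3-oxopropanoate
Product: 2 ethyl 2-(benzoyloxy)-3-(4-methoxyphenyl)-3-oxopropanoate (racemic)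
Conditions: (PhCO2)2 (1.05 equiv), K2CO3 (1.2 equiv), MeCN, 0 °C → rt, 4 h
Reagents that add atoms: dibenzoyl peroxide, O=C(OOC(=O)c1ccccc1)c1ccccc1
Why: Electrophilic α-benzoyloxylation of a β-ketoester enolate, in which the stabilised enolate attacks the weak O–O bond and expels benzoate; the new stereocentre is racemic and irrelevant because it is flattened in step 2.

**Step 2**
Reactants: 2 ethyl 2-(benzoyloxy)-3-(4-methoxyphenyl)-3-oxopropanoate; 3 phloroglucinol (benzene-1,3,5-triol)
Product: 6 5,7-dihydroxy-2-(4-methoxyphenyl)-4-oxo-4H-chromen-3-yl benzoate, via benzoyloxy acylketene 4 (not isolated), via benzoyloxy diketone 5 (not isolated)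
Conditions: neat melt, 2 (1.3 equiv), 230–240 °C, N2 sweep, 1 h (or solvent-free microwave heating, same temperature, 10 min)
Reagents that add atoms: none
Why: Proposed new method: above 200 °C the β-ketoester loses ethanol to acylketene 4, which C-acylates the very electron-rich phloroglucinol (directly or by O-acylation and thermal Fries shift) to diketone 5, whose ortho-hydroxyl adds to the aryl ketone and dehydrates to the γ-pyrone with the α-benzoyloxy group left as the C3 enol ester; the closest known reaction is the Mentzer pyrone synthesis of 5,7-dihydroxyflavones from phloroglucinol and ethyl aroylacetates, including α-alkyl and α-methoxy esters that give 3-substituted flavones, and the symmetry of phloroglucinol removes any regiochemical question.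

**Step 3**
Reactants: 6 5,7-dihydroxy-2-(4-methoxyphenyl)-4-oxo-4H-chromen-3-yl benzoate
Product: 7 5-hydroxy-2-(4-methoxyphenyl)-7-[(3-methylbut-2-en-1-yl)oxy]-4-oxo-4H-chromen-3-yl benzoate
Conditions: prenyl bromide (1.1 equiv), K2CO3 (1.2 equiv), dry acetone, rt → 40 °C, 8 h
Reagents that add atoms: prenyl bromide (1-bromo-3-methylbut-2-ene), CC(C)=CCBr
Why: Williamson ether synthesis in which only the 7-OH reacts, because it is the most acidic phenol (vinylogous acid para to the C4 carbonyl), the 5-OH is locked in a hydrogen bond to C4=O and O3 is blocked as the benzoate.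

**Step 4**
Reactants: 7 5-hydroxy-2-(4-methoxyphenyl)-7-[(3-methylbut-2-en-1-yl)oxy]-4-oxo-4H-chromen-3-yl benzoate
Product: 8 3,5-dihydroxy-2-(4-methoxyphenyl)-7-[(3-methylbut-2-en-1-yl)oxy]-4H-chromen-4-one (target)
Conditions: NH3 (7 M in MeOH, 10 equiv), THF, 0 °C → rt, Ar, 3 h; then AcOH to pH 5
Reagents that add atoms: none
Why: Ammonolysis of an activated enol ester, which is far more electrophilic than anything else present, so the prenyl ether, the aryl methyl ether and the chromone stay untouched, and exclusion of air prevents oxidation of the flavonolate.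

**Compound list**
1 | ethyl 3-(4-methoxyphenyl)-3-oxopropanoate | CCOC(=O)CC(=O)c1ccc(OC)cc1 | starting material
2 | ethyl 2-(benzoyloxy)-3-(4-methoxyphenyl)-3-oxopropanoate (racemic) | CCOC(=O)C(OC(=O)c1ccccc1)C(=O)c1ccc(OC)cc1 | intermediate
3 | phloroglucinol (benzene-1,3,5-triol) | Oc1cc(O)cc(O)c1 | starting material
4 | 1-(4-methoxyphenyl)-1,3-dioxoprop-2-en-2-yl benzoate (acylketene, not isolated) | O=C=C(OC(=O)c1ccccc1)C(=O)c1ccc(OC)cc1 | intermediate
5 | 1-(4-methoxyphenyl)-1,3-dioxo-3-(2,4,6-trihydroxyphenyl)propan-2-yl benzoate (not isolated) | COc1ccc(cc1)C(=O)C(OC(=O)c1ccccc1)C(=O)c1c(O)cc(O)cc1O | intermediate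
6 | 5,7-dihydroxy-2-(4-methoxyphenyl)-4-oxo-4H-chromen-3-yl benzoate | COc1ccc(-c2oc3cc(O)cc(O)c3c(=O)c2OC(=O)c2ccccc2)cc1 | intermediate
7 | 5-hydroxy-2-(4-methoxyphenyl)-7-[(3-methylbut-2-en-1-yl)oxy]-4-oxo-4H-chromen-3-yl benzoate | COc1ccc(-c2oc3cc(OCC=C(C)C)cc(O)c3c(=O)c2OC(=O)c2ccccc2)cc1 | intermediate
8 | 3,5-dihydroxy-2-(4-methoxyphenyl)-7-[(3-methylbut-2-en-1-yl)oxy]-4H-chromen-4-one | COc1ccc(-c2oc3cc(OCC=C(C)C)cc(O)c3c(=O)c2O)cc1 | target

**Totals**
Total step count: 4. Longest linear sequence: 4 steps (1 → 2 → 6 → 7 → 8).

**Steps most likely to fail, with fallbacks**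

The most likely failure is step 2: the benzoate may scramble onto phenolic oxygens, some 2 may be lost by hydrolysis and decarboxylation, or Pechmann-type coumarin may form. The fallback gives up the one-step annulation for the classical stepwise build of ring C and sets out from 3. Hoesch acylation of 3 with benzoyloxyacetonitrile (ZnCl2, HCl gas, Et2O, 0 °C) precipitates 2-(benzoyloxy)-1-(2,4,6-trihydroxyphenyl)ethan-1-iminium chloride F1. Hot water hydrolyses this to 2-oxo-2-(2,4,6-trihydroxyphenyl)ethyl benzoate F2. Allan–Robinson condensation of F2 with 4-methoxybenzoic anhydride and sodium 4-methoxybenzoate at 170–180 °C gives the fully aroylated flavonol 3-(benzoyloxy)-2-(4-methoxyphenyl)-4-oxo-4H-chromene-5,7-diyl bis(4-methoxybenzoate) F3. This is saponified without purification (KOH, aqueous EtOH, reflux under N2, then acid) to kaempferide F4. F4 is prenylated on its most acidic 7-OH with 1.0 equiv prenyl bromide and K2CO3 in acetone, and the route is rejoined at 8.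

Second is step 1: a second benzoyloxylation of 2 or radical side reactions of the peroxide may occur. The fallback replaces electrophilic oxygenation by halogenation and nucleophilic displacement and sets out from 1. NBS with catalytic NH4OAc in Et2O at rt gives ethyl 2-bromo-3-(4-methoxyphenyl)-3-oxopropanoate F5. Potassium benzoate in DMF at rt displaces the bromide and the route is rejoined at 2.

Third is step 3: carbonate may cause partial loss of the 3-O-benzoate followed by O3-alkylation, or C-prenylation or 5-O-alkylation may compete. The fallback replaces phenoxide alkylation by a redox condensation under neutral conditions and sets out from 6. Mitsunobu etherification with 3-methylbut-2-en-1-ol, PPh3 and DIAD in THF (0 °C → rt) engages only the acidic, non-chelated 7-OH and rejoins the route at 7. It makes no new compound (none F0).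

**Further compounds**
F1 | step 2 | 2-(benzoyloxy)-1-(2,4,6-trihydroxyphenyl)ethan-1-iminium chloride | [Cl-].[NH2+]=C(COC(=O)c1ccccc1)c1c(O)cc(O)cc1O
F2 | step 2 | 2-oxo-2-(2,4,6-trihydroxyphenyl)ethyl benzoate | O=C(COC(=O)c1ccccc1)c1c(O)cc(O)cc1O
F3 | step 2 | 3-(benzoyloxy)-2-(4-methoxyphenyl)-4-oxo-4H-chromene-5,7-diyl bis(4-methoxybenzoate) | COc1ccc(cc1)-c1oc2cc(OC(=O)c3ccc(OC)cc3)cc(OC(=O)c3ccc(OC)cc3)c2c(=O)c1OC(=O)c1ccccc1
F4 | step 2 | kaempferide (3,5,7-trihydroxy-2-(4-methoxyphenyl)-4H-chromen-4-one) | COc1ccc(-c2oc3cc(O)cc(O)c3c(=O)c2O)cc1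
F5 | step 1 | ethyl 2-bromo-3-(4-methoxyphenyl)-3-oxopropanoate | CCOC(=O)C(Br)C(=O)c1ccc(OC)cc1
F0 | step 3 | none | none
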